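The earlier runs and the new flask are calculated with made-up constants, and the scatter is random.

Dawn is the flask we are asked about, and all we have besides its early readings is spring, charged with twice as much Qd.

| flask | Qd | remark | time |
|---|---|---|---|
| dawn | 0.020 M | the very flask that is asked about, followed so far |  |
| spring | 0.040 M | run made earlier |  |
| flask | 0.020 M |  | 20 h |

- dawn (time / h: Qb / %): 4.00: 15.0; 5.00: 18.6
- spring (time / h: Qb / %): 5.00: 9.8; 6.00: 10.8; 8.00: 13.3; 10.0: 15.5; 12.0: 16.9; 15.0: 18.8

(scatter of a reading: 0.3 percentage points)

* when, up to 20 h, the flask holds most Qb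
* the amount of Qb, in percent of the Qd charged, at that time
* the first time at which Qb reaches 12%, in the same percent

At 5.00 h dawn holds 3.72 mM of Qb and spring 3.92 mM. These lie close, so we read Qb as one curve in concentration while solid remains, and divide by the charge to get the percent.

We bracket dawn with two versions. In the low one, dawn's solid Qd, the limiting reagent, gives out at spring's last reading and Qb stands at 7.52 mM, or 37.6% of dawn's charge. In the high one, the solid outlasts the run and Qb keeps spring's last slope of 0.253 mM h⁻¹. That gives 8.79 mM, our shared level: the concentration the common curve reaches by the longest time, or 43.9% of dawn's charge. Spring's slope was 0.467 mM h⁻¹ earlier, so the straight line runs high, and we expect dawn between the two, with a late peak.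

The forecast gave 39% at 19 h, and the asked level at 3.2 h, with this caution: “This is an extrapolation, since the solubility is unknown.”

The simulation gives 39.8% at 20.0 h, and the asked level at 3.24 h.

    Qa ⇌ Qb (K = 1.00, k = 6.40 × 10⁻⁵ s⁻¹)
    Qb ⇌ Qc (K = 0.330, k = 0.00460 s⁻¹)
    Qd ⇌ Qa, rate k3*(cs3 - [Qa]) while solid is left; crystals form when [Qa] > cs3 (solubility = 8.60 mM, k = 2.70 × 10⁻⁴ s⁻¹)

That best is 7.96 mM of Qb, inside our band. Now take the neighbour charged with 0.050 M of Qd, all else held. The same two levels, divided by its charge, give 15.0% and 17.6%. It reaches 15.9% of Qb, and at 20.0 h it still has 61.9% of its charge as Qd.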